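## Structural features

The target is a C–C linked biflavonoid made of two 4H-chromen-4-one units. Unit 1 is a 2,3-diarylchromone with 5-OH and 7-OMe on ring A and a 4-hydroxyphenyl group at C2. Unit 2 is a 5,7-dihydroxyflavone whose 4-methoxyphenyl ring B is bonded through its C3' to C3 of unit 1, so one benzene ring serves both as the C3 aryl group of unit 1 and as ring B of unit 2. There is no stereocentre; the only stereochemical element in the route is the geometry of a tetrasubstituted alkene in acyclic intermediates. Six oxygen substituents sit on the periphery: four free phenols (two hydrogen-bonded to the C4 carbonyls) and two methyl ethers at C7 of unit 1 and C4' of unit 2, so the protecting-group plan has to tell these positions apart. The fragile parts are the γ-pyranone rings (opened by hydroxide and strong nucleophiles), the electron-rich phloroglucinol rings (easily alkylated or acylated) and the two methyl ethers that must survive the last deprotection. The real difficulty is the fully substituted C2=C3 bond of unit 1, flanked by two aryl groups, one of which carries an ortho methoxy group and the whole of unit 2. The key step exploits ring A of unit 1 being a phloroglucinol ether: C4a is ortho to O1 and to the C5 oxygen and para to the C7 oxygen, so the C4 carbonyl can be joined to C4a last by intramolecular electrophilic acylation, with both aryl groups already in place on an acyclic acrylic acid.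

## Logic of the disconnections

16 ⇒ 15. The three benzyl–oxygen bonds and the methyl–oxygen bond at C5 of unit 1 are put back. The cut is made here because the methyl ether to be removed is the only one peri to a carbonyl, so one boron Lewis acid can take it off together with the benzyl groups. The gain is that no free phenol is carried and ring A of unit 1 can be handled as a symmetric dimethyl ether. The forward step must spare the unchelated methyl ethers at C7 of unit 1 and C4' of unit 2.

15 ⇒ 12 + 13. C2–C3 and O1–C2 of unit 2 are cut. Ring A of unit 2 then comes from the purchasable 13, and unit 2 shrinks to the methyl ester of 12, whose carbonyl carbon becomes C2. The forward step is a Claisen acylation of the dianion of 13 by a rather electron-rich ester, followed by cyclodehydration through 14, and it must leave the pyranone of unit 1 alone.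

12 ⇒ 10 (through 11). C4–C4a of unit 1 is cut. This is the most nucleophilic carbon of the molecule facing an acyl carbon, and the cut turns the crowded bicycle into an acyclic acrylic acid whose four substituents can be introduced one at a time. The forward step needs the carboxyl and aryloxy groups cis, or able to become cis, and an activation mild enough for a benzyl ether and a methyl ester.

10 ⇒ 9. The acid is masked as its tert-butyl ester, which survives the basic steps and is orthogonal to the methyl ester. The unmasking must not alkylate the dimethoxyphenoxy ring with the tert-butyl cation.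

9 ⇒ 7 + 8. The vinylic C–O bond (future O1–C2 of unit 1) is cut. This brings in ring A of unit 1 as the symmetric, purchasable 8 and leaves an activated enol sulfonate. The forward step is an addition–elimination at a crowded β-carbon, which must win over attack at sulfur.

7 ⇒ 6. The O–S bond is cut, returning the β-keto ester. The forward step must sulfonylate oxygen, not carbon; the alkene geometry is of secondary importance (see the remark before the steps).

6 ⇒ 4 + 5. The bond between the α-carbon and the ketone carbon (future C2–C3 of unit 1) is cut. This attaches the future C2 aryl group as the acid chloride 5. The forward step is a C-acylation of an ester enolate that must not touch the methyl ester.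

4 ⇒ 1 + 2 (through 3). The bond between the α-carbon and the arene (future C3–aryl bond of unit 1) is cut. Both pieces are purchasable, and the ortho-methoxy and para-ester pattern of the shared ring is bought ready-made in 2. The forward coupling must tolerate two ester groups, which calls for a zinc enolate, not a lithium enolate.

## Other disconnections considered

Alternative 1: The cut removes C4–C4a and O1–C8a of unit 2, so ring A of unit 2 arrives as an aryne. In the forward direction the arylpropiolic acid A1, which carries the finished unit 1, would be treated with the silyl aryl triflate A2 and CsF. The released 3,5-bis(benzyloxy)benzyne A3 would be attacked by the carboxylate at the aryne carbon remote from the neighbouring benzyloxy group. The aryl anion formed next to that group would then take over the acyl group to give the 2-hydroxyaryl ynone A4, and a later 6-endo oxa-Michael closure would be needed to reach 15.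
- In its favour: two bonds form in one fluoride-mediated, metal-free operation, regiochemistry is steered by the alkoxy group next to the aryne, and nothing strongly acidic or basic touches unit 1.
- Against it: A1 would have to be made from 12 by several functional-group changes at the ester, A2 needs a multistep synthesis whereas 13 can be bought, arylpropiolic acids are prone to decarboxylation under fluoride, and the ynone can also close 5-exo to an aurone.
- Comparison: on bonds formed in the key operation the alternative is better, and on mildness toward unit 1 it is at least equal. On structure it leaves the pyranone of unit 2 still open, and on step count it is longer by the steps needed for A1 and A2.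

Alternative 2: The cut is C4a–C5 of unit 2, which unravels ring A of unit 2 into a polyketide chain on a preformed pyranone. In the forward direction base would convert the keto ester side chain of A5 into an extended enolate. The pyranone carbon next to the side chain would attack the terminal ester in a six-membered Claisen closure, and tautomerisation would give the resorcinol ring of A6 as the free 5,7-diol.
- In its favour: unit 2 never needs benzyl groups, so the end game only has to remove one benzyl and one chelated methyl group; on protecting-group economy this is better than the chosen plan. The position of the two hydroxyl groups is unambiguous.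
- Against it: A5 is a polycarbonyl compound with several acidic sites, its assembly from 12 would take several strong-base acylations, and the cyclisation has to compete with aldol closure onto the pyranone carbonyl, lactonisation and opening of either pyranone by alkoxide.
- Comparison: mechanistically a carbanion Claisen replaces the electrophilic acylation of the chosen plan, and both avoid strong Lewis acids at the ring-forming event, where they are equal. Structurally the alternative builds a ring that the chosen plan buys in 13, and it is longer in steps.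

Alternative 3: The cut is at C2–C3 and O1–C2 of unit 1, the same pyranone as in the chosen plan but opened on the other side. In the forward direction the deoxybenzoin A7, which already carries unit 2, would be O-aroylated with 5. A base-induced Baker–Venkataraman shift of the aroyl group to the benzylic carbon and cyclodehydration would give A8, which is identical with 15.
- In its favour: this is the classical route to 2,3-diarylchromones, the benzylic methylene is more acidic than a methyl ketone, there is no alkene geometry to consider and no substitution at a crowded vinylic carbon, and it lands on 15 with unit 2 complete. On precedent and on simplicity of the ring-forming event it is the equal of the chosen plan, arguably the better.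
- Against it: making A7 requires a Friedel–Crafts or Hoesch acylation of 8 under strong Lewis acid with the benzyl ethers of unit 2 present (the chelated one is labile), with an ortho/para question on the phenol. If unit 2 were built afterwards instead, the free chelated phenol and the enolisable benzylic ketone would interfere with the Claisen chemistry. The most crowded bond, C2–C3, would also be formed last on a large and valuable substrate.
- Comparison: step count is about equal. The chosen plan confines the crowded bond formation to a small acyclic fragment. The deoxybenzoin logic is kept in reserve, in an early-stage form, as the fallback for the key step.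

Key step: step 6

Remark: the acid chloride 5 and the acetophenone 13 are taken as purchasable materials.
Remark: 7, 9, 10 and 11 are drawn as Z isomers (oxygen substituent cis to the carboxyl carbon); E isomers or mixtures should converge on 12 in step 6, because the activated acyl species can rotate about C2–C3.

## Route

Step 1
Reactants: 1 tert-butyl bromoacetate; 2 methyl 3-bromo-4-methoxybenzoate
Product: 4 tert-butyl 2-[2-methoxy-5-(methoxycarbonyl)phenyl]acetate, via (2-tert-butoxy-2-oxoethyl)zinc bromide 3 (not isolated)
Conditions: 1, Zn dust (Me3SiCl-activated), THF, 25 °C; then 2, Pd(dba)2 (2 mol %), P(t-Bu)3 (2 mol %), 25 → 50 °C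
Reagents that add atoms: none
Why: Zinc insertion gives the Reformatsky reagent 3, which undergoes Negishi-type α-arylation (oxidative addition of zerovalent palladium into the C–Br bond of 2, transmetalation, reductive elimination); the zinc enolate is mild enough to leave both ester groups untouched, which a lithium enolate would not guarantee.

Step 2
Reactants: 4 tert-butyl 2-[2-methoxy-5-(methoxycarbonyl)phenyl]acetate; 5 4-(benzyloxy)benzoyl chloride
Product: 6 tert-butyl 3-[4-(benzyloxy)phenyl]-2-[2-methoxy-5-(methoxycarbonyl)phenyl]-3-oxopropanoate (racemic; the C2 centre is labile and is destroyed in step 3)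
Conditions: LiN(SiMe3)2 (2.1 equiv), THF, −78 °C; 5 (1.0 equiv), −78 → 0 °C; aq. NH4Cl
Reagents that add atoms: none
Why: Claisen-type C-acylation of the lithium enolate of an arylacetic ester by an acid chloride; the second equivalent of base deprotonates the β-keto ester as it forms, which prevents proton exchange and double acylation, and at −78 °C the acid chloride reacts far faster than the methyl benzoate.

Step 3
Reactants: 6 tert-butyl 3-[4-(benzyloxy)phenyl]-2-[2-methoxy-5-(methoxycarbonyl)phenyl]-3-oxopropanoate
Product: 7 tert-butyl (2Z)-3-[4-(benzyloxy)phenyl]-2-[2-methoxy-5-(methoxycarbonyl)phenyl]-3-{[(4-methylphenyl)sulfonyl]oxy}prop-2-enoate (sulfonyloxy group cis to the tert-butyl ester)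
Conditions: TsCl (1.5 equiv), TMEDA (1.5 equiv), LiCl (1.5 equiv), MeCN, 0 → 25 °C
Reagents that add atoms: p-toluenesulfonyl chloride, Cc1ccc(cc1)S(Cl)(=O)=O
Why: O-sulfonylation of a β-keto ester enolate (enol tosylate formation); lithium chelation between the enolate oxygen and the ester carbonyl should hold these cis and favour the Z enol tosylate, and the doubly stabilised, hindered enolate reacts at oxygen.

Step 4
Reactants: 7 tert-butyl (2Z)-3-[4-(benzyloxy)phenyl]-2-[2-methoxy-5-(methoxycarbonyl)phenyl]-3-{[(4-methylphenyl)sulfonyl]oxy}prop-2-enoate; 8 3,5-dimethoxyphenol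
Product: 9 tert-butyl (2Z)-3-[4-(benzyloxy)phenyl]-3-(3,5-dimethoxyphenoxy)-2-[2-methoxy-5-(methoxycarbonyl)phenyl]prop-2-enoate
Conditions: Cs2CO3 (2 equiv), DMF, 60 °C
Reagents that add atoms: none
Why: Nucleophilic vinylic substitution by addition–elimination: the caesium phenoxide adds to the β-carbon of the acrylate, the ester- and aryl-stabilised carbanion expels tosylate, and the hard oxygen end of the phenoxide is favoured in DMF; the geometry of 9 is not critical for step 6.

Step 5
Reactants: 9 tert-butyl (2Z)-3-[4-(benzyloxy)phenyl]-3-(3,5-dimethoxyphenoxy)-2-[2-methoxy-5-(methoxycarbonyl)phenyl]prop-2-enoate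
Product: 10 (2Z)-3-[4-(benzyloxy)phenyl]-3-(3,5-dimethoxyphenoxy)-2-[2-methoxy-5-(methoxycarbonyl)phenyl]prop-2-enoic acid
Conditions: CF3CO2H/CH2Cl2 (1:4), 1,3-dimethoxybenzene (5 equiv), 0 → 25 °C; evaporation, trituration with hexane
Reagents that add atoms: none
Why: Acidolysis of a tert-butyl ester by alkyl–oxygen cleavage; the methyl ester, the benzyl ether and the deactivated (push–pull) enol ether should tolerate dilute acid in the absence of water, and the unhindered scavenger arene takes up the tert-butyl cation that would otherwise alkylate the dimethoxyphenoxy ring.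

Step 6
Reactants: 10 (2Z)-3-[4-(benzyloxy)phenyl]-3-(3,5-dimethoxyphenoxy)-2-[2-methoxy-5-(methoxycarbonyl)phenyl]prop-2-enoic acid
Product: 12 methyl 3-{2-[4-(benzyloxy)phenyl]-5,7-dimethoxy-4-oxo-4H-chromen-3-yl}-4-methoxybenzoate, via mixed trifluoroacetic anhydride 11 (not isolated)
Conditions: (CF3CO)2O (3 equiv), CH2Cl2, 0 → 25 °C
Reagents that add atoms: none
Why: The anhydride converts the acid into the mixed anhydride 11, which reacts as an acylium equivalent. Its acyl carbon attacks the carbon of the 3,5-dimethoxyphenoxy ring that is ortho to the ether oxygen, ortho to one methoxy group and para to the other, and loss of a proton restores the arene; this is the intramolecular Friedel–Crafts acylation used to close chromones and xanthones from aryloxy acids. The one ring closed is the six-membered pyranone of unit 1, by 6-exo-trig attack at the acyl carbon with the reacting arene bond inside the new ring. No stereocentre is formed. The selectivity needed is that the acyl group reaches the phenoxy ring and not the 4-benzyloxyphenyl ring, which requires carboxyl and aryloxy cis. The acylium form is a vinylogous oxocarbenium ion with a ketene resonance form and a low barrier to rotation about C2–C3, so E and Z acyl species should interconvert and drain through the much faster closure onto the triply oxygen-activated ring, whereas closure onto the other ring would make a five-membered indenone at a position meta to its oxygen. The two ortho positions of the symmetric phenoxy ring are equivalent, so only one regioisomer can arise. Because the arene is as nucleophilic as a phloroglucinol triether, no strong Lewis acid is required, and the benzyl ether and the methyl ester should survive.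

Step 7
Reactants: 12 methyl 3-{2-[4-(benzyloxy)phenyl]-5,7-dimethoxy-4-oxo-4H-chromen-3-yl}-4-methoxybenzoate; 13 1-[2,4-bis(benzyloxy)-6-hydroxyphenyl]ethan-1-one
Product: 15 5,7-bis(benzyloxy)-2-(3-{2-[4-(benzyloxy)phenyl]-5,7-dimethoxy-4-oxo-4H-chromen-3-yl}-4-methoxyphenyl)-4H-chromen-4-one, via 1,3-diketone 14 (not isolated)
Conditions: 13 (2.5 equiv), LiN(SiMe3)2 (6 equiv), THF, −78 → −10 °C; 12, −10 → 25 °C; then AcOH (excess), THF distilled off, 100 °C
Reagents that add atoms: none
Why: Crossed Claisen condensation of the lithium dianion of an ortho-hydroxyacetophenone with an aryl methyl ester, the direct variant of the Baker–Venkataraman flavone synthesis, driven by deprotonation of 14; the acetate-buffered acetic acid then effects cyclodehydration (phenol adds to the aryl ketone, water is lost) without endangering the benzyl ethers, and the fully substituted C2 of unit 1 shields that pyranone from conjugate attack.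

Step 8
Reactants: 15 5,7-bis(benzyloxy)-2-(3-{2-[4-(benzyloxy)phenyl]-5,7-dimethoxy-4-oxo-4H-chromen-3-yl}-4-methoxyphenyl)-4H-chromen-4-one
Product: 16 5,7-dihydroxy-2-{3-[5-hydroxy-2-(4-hydroxyphenyl)-7-methoxy-4-oxo-4H-chromen-3-yl]-4-methoxyphenyl}-4H-chromen-4-one (target)
Conditions: BCl3 (1 M in CH2Cl2, 10 equiv), C6HMe5 (10 equiv), CH2Cl2, −78 → 25 °C; aq. NaHCO3
Reagents that add atoms: none
Why: Lewis-acid ether cleavage: the boron trihalide removes the three benzyl groups at low temperature with the non-basic arene trapping the benzyl cations, and on warming it cleaves the one methyl ether held in a six-membered chelate with the C4 carbonyl of unit 1 (chloride attacks the methyl group); the unchelated methyl ethers at C7 of unit 1 and C4' of unit 2 are not activated toward this reagent.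

## Compound list

1 | tert-butyl bromoacetate | CC(C)(C)OC(=O)CBr | starting material
2 | methyl 3-bromo-4-methoxybenzoate | COC(=O)c1ccc(OC)c(Br)c1 | starting material
3 | (2-tert-butoxy-2-oxoethyl)zinc bromide | CC(C)(C)OC(=O)C[Zn]Br | intermediate (not isolated)
4 | tert-butyl 2-[2-methoxy-5-(methoxycarbonyl)phenyl]acetate | COC(=O)c1ccc(OC)c(CC(=O)OC(C)(C)C)c1 | intermediate
5 | 4-(benzyloxy)benzoyl chloride | O=C(Cl)c1ccc(OCc2ccccc2)cc1 | starting material
6 | tert-butyl 3-[4-(benzyloxy)phenyl]-2-[2-methoxy-5-(methoxycarbonyl)phenyl]-3-oxopropanoate (racemic) | COC(=O)c1ccc(OC)c(C(C(=O)OC(C)(C)C)C(=O)c2ccc(OCc3ccccc3)cc2)c1 | intermediate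
7 | tert-butyl (2Z)-3-[4-(benzyloxy)phenyl]-2-[2-methoxy-5-(methoxycarbonyl)phenyl]-3-{[(4-methylphenyl)sulfonyl]oxy}prop-2-enoate | CC(C)(C)OC(=O)/C(c1cc(C(=O)OC)ccc1OC)=C(\OS(=O)(=O)c1ccc(C)cc1)c1ccc(OCc2ccccc2)cc1 | intermediate
8 | 3,5-dimethoxyphenol | COc1cc(O)cc(OC)c1 | starting material
9 | tert-butyl (2Z)-3-[4-(benzyloxy)phenyl]-3-(3,5-dimethoxyphenoxy)-2-[2-methoxy-5-(methoxycarbonyl)phenyl]prop-2-enoate | CC(C)(C)OC(=O)/C(c1cc(C(=O)OC)ccc1OC)=C(\Oc1cc(OC)cc(OC)c1)c1ccc(OCc2ccccc2)cc1 | intermediate
10 | (2Z)-3-[4-(benzyloxy)phenyl]-3-(3,5-dimethoxyphenoxy)-2-[2-methoxy-5-(methoxycarbonyl)phenyl]prop-2-enoic acid | OC(=O)/C(c1cc(C(=O)OC)ccc1OC)=C(\Oc1cc(OC)cc(OC)c1)c1ccc(OCc2ccccc2)cc1 | intermediate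
11 | (2Z)-3-[4-(benzyloxy)phenyl]-3-(3,5-dimethoxyphenoxy)-2-[2-methoxy-5-(methoxycarbonyl)phenyl]prop-2-enoic trifluoroacetic anhydride | O=C(OC(=O)C(F)(F)F)/C(c1cc(C(=O)OC)ccc1OC)=C(\Oc1cc(OC)cc(OC)c1)c1ccc(OCc2ccccc2)cc1 | intermediate (not isolated)
12 | methyl 3-{2-[4-(benzyloxy)phenyl]-5,7-dimethoxy-4-oxo-4H-chromen-3-yl}-4-methoxybenzoate | COc1cc(OC)c2c(=O)c(-c3cc(C(=O)OC)ccc3OC)c(-c3ccc(OCc4ccccc4)cc3)oc2c1 | intermediate
13 | 1-[2,4-bis(benzyloxy)-6-hydroxyphenyl]ethan-1-one | CC(=O)c1c(O)cc(OCc2ccccc2)cc1OCc1ccccc1 | starting material
14 | 1-[2,4-bis(benzyloxy)-6-hydroxyphenyl]-3-(3-{2-[4-(benzyloxy)phenyl]-5,7-dimethoxy-4-oxo-4H-chromen-3-yl}-4-methoxyphenyl)propane-1,3-dione | COc1cc(OC)c2c(=O)c(-c3cc(C(=O)CC(=O)c4c(O)cc(OCc5ccccc5)cc4OCc4ccccc4)ccc3OC)c(-c3ccc(OCc4ccccc4)cc3)oc2c1 | intermediate (not isolated)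
15 | 5,7-bis(benzyloxy)-2-(3-{2-[4-(benzyloxy)phenyl]-5,7-dimethoxy-4-oxo-4H-chromen-3-yl}-4-methoxyphenyl)-4H-chromen-4-one | COc1cc(OC)c2c(=O)c(-c3cc(-c4cc(=O)c5c(OCc6ccccc6)cc(OCc6ccccc6)cc5o4)ccc3OC)c(-c3ccc(OCc4ccccc4)cc3)oc2c1 | intermediate
16 | 5,7-dihydroxy-2-{3-[5-hydroxy-2-(4-hydroxyphenyl)-7-methoxy-4-oxo-4H-chromen-3-yl]-4-methoxyphenyl}-4H-chromen-4-one | COc1cc(O)c2c(=O)c(-c3cc(-c4cc(=O)c5c(O)cc(O)cc5o4)ccc3OC)c(-c3ccc(O)cc3)oc2c1 | target

## Step count and least certain steps

Total step count: 8. Longest linear sequence: 8 steps (1 → 4 → 6 → 7 → 9 → 10 → 12 → 15 → 16); the other building blocks (2, 5, 8, 13) enter as purchased materials.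

Step 6 (key step). What may go wrong: intermolecular trifluoroacetylation of the very electron-rich phenoxy ring before it cyclises; acid-induced cleavage of the aryl vinyl ether; or incomplete E/Z interconversion, so that part of the material closes onto the 4-benzyloxyphenyl ring. Fallback: the pyranone of unit 1 would be closed from the other side by deoxybenzoin chemistry, setting out from 4 and coming back to the route at 12. Acidolysis of 4 (CF3CO2H, CH2Cl2) would give 2-[2-methoxy-5-(methoxycarbonyl)phenyl]acetic acid F1. Friedel–Crafts acylation of 8 with this acid in BF3·OEt2 at 80 °C would give the deoxybenzoin methyl 3-[2-(2-hydroxy-4,6-dimethoxyphenyl)-2-oxoethyl]-4-methoxybenzoate F2. O-aroylation with 5 in pyridine would give the aryl ester methyl 3-[2-(2-{[4-(benzyloxy)benzoyl]oxy}-4,6-dimethoxyphenyl)-2-oxoethyl]-4-methoxybenzoate F3. A Baker–Venkataraman shift with LiN(SiMe3)2 in THF would move the aroyl group to the benzylic carbon to give methyl 3-{1-[4-(benzyloxy)phenyl]-3-(2-hydroxy-4,6-dimethoxyphenyl)-1,3-dioxopropan-2-yl}-4-methoxybenzoate F4, and cyclodehydration in AcOH with catalytic H2SO4 would deliver 12.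

Step 4. What may go wrong: attack of the phenoxide at sulfur instead of at the hindered β-carbon, transferring the tosyl group and returning the enolate of 6; slow addition because the 4-benzyloxyphenyl donor lowers the electrophilicity of the β-carbon; or C-attack by the ambident phenoxide. Fallback: the C–O bond would be made by cross-coupling instead of addition–elimination, setting out from 6 and coming back at 9. Chelation-controlled enol triflation of 6 (Tf2O, aqueous LiOH, toluene, 0 °C) would give tert-butyl (2Z)-3-[4-(benzyloxy)phenyl]-2-[2-methoxy-5-(methoxycarbonyl)phenyl]-3-{[(trifluoromethyl)sulfonyl]oxy}prop-2-enoate F5. Coupling of this with 8 under Pd2(dba)3, a bulky di-tert-butylbiarylphosphine and K3PO4 in toluene at 90 °C (vinyl–oxygen reductive elimination from divalent palladium) would give 9.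

Step 7. What may go wrong: sluggish acylation of the dianion by an ester deactivated by its para methoxy group, self-condensation of the acetophenone on long reaction times, or opening of the pyranone of unit 1 by excess enolate or amide. Fallback: the acyl group would be transferred intramolecularly from a more reactive acyl donor, setting out from 12 and coming back at 14. Saponification of 12 (LiOH, THF/H2O, 25 °C) would give 3-{2-[4-(benzyloxy)phenyl]-5,7-dimethoxy-4-oxo-4H-chromen-3-yl}-4-methoxybenzoic acid F6. Steglich esterification with 13 (EDC·HCl, DMAP, CH2Cl2) would give 2-acetyl-3,5-bis(benzyloxy)phenyl 3-{2-[4-(benzyloxy)phenyl]-5,7-dimethoxy-4-oxo-4H-chromen-3-yl}-4-methoxybenzoate F7. A Baker–Venkataraman rearrangement (KOt-Bu, THF, 0 → 25 °C) would give 14, which would be cyclodehydrated to 15 as in the second stage of step 7.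

Step 8. What may go wrong: incomplete cleavage of the chelated methyl ether at temperatures that still spare the two methyl ethers to be kept, over-demethylation on prolonged exposure, or C-benzylation of the phloroglucinol ring of unit 2 if cation trapping is inefficient. Fallback: the two deprotections would be separated, setting out from 15 and coming back at 16. Hydrogenolysis (H2, 10% Pd/C, THF/MeOH) would remove the benzyl groups and give 2-{3-[2-(4-hydroxyphenyl)-5,7-dimethoxy-4-oxo-4H-chromen-3-yl]-4-methoxyphenyl}-5,7-dihydroxy-4H-chromen-4-one F8. The peri methyl ether of unit 1 would then be cleaved selectively by chelation with AlCl3 in MeCN at 60 °C to give 16.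

## Further compounds

F1 | step 6 | 2-[2-methoxy-5-(methoxycarbonyl)phenyl]acetic acid | COC(=O)c1ccc(OC)c(CC(=O)O)c1
F2 | step 6 | methyl 3-[2-(2-hydroxy-4,6-dimethoxyphenyl)-2-oxoethyl]-4-methoxybenzoate | COC(=O)c1ccc(OC)c(CC(=O)c2c(O)cc(OC)cc2OC)c1
F3 | step 6 | methyl 3-[2-(2-{[4-(benzyloxy)benzoyl]oxy}-4,6-dimethoxyphenyl)-2-oxoethyl]-4-methoxybenzoate | COC(=O)c1ccc(OC)c(CC(=O)c2c(OC(=O)c3ccc(OCc4ccccc4)cc3)cc(OC)cc2OC)c1
F4 | step 6 | methyl 3-{1-[4-(benzyloxy)phenyl]-3-(2-hydroxy-4,6-dimethoxyphenyl)-1,3-dioxopropan-2-yl}-4-methoxybenzoate | COC(=O)c1ccc(OC)c(C(C(=O)c2ccc(OCc3ccccc3)cc2)C(=O)c2c(O)cc(OC)cc2OC)c1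
F5 | step 4 | tert-butyl (2Z)-3-[4-(benzyloxy)phenyl]-2-[2-methoxy-5-(methoxycarbonyl)phenyl]-3-{[(trifluoromethyl)sulfonyl]oxy}prop-2-enoate | CC(C)(C)OC(=O)/C(c1cc(C(=O)OC)ccc1OC)=C(\OS(=O)(=O)C(F)(F)F)c1ccc(OCc2ccccc2)cc1
F6 | step 7 | 3-{2-[4-(benzyloxy)phenyl]-5,7-dimethoxy-4-oxo-4H-chromen-3-yl}-4-methoxybenzoic acid | COc1cc(OC)c2c(=O)c(-c3cc(C(=O)O)ccc3OC)c(-c3ccc(OCc4ccccc4)cc3)oc2c1
F7 | step 7 | 2-acetyl-3,5-bis(benzyloxy)phenyl 3-{2-[4-(benzyloxy)phenyl]-5,7-dimethoxy-4-oxo-4H-chromen-3-yl}-4-methoxybenzoate | COc1cc(OC)c2c(=O)c(-c3cc(C(=O)Oc4cc(OCc5ccccc5)cc(OCc5ccccc5)c4C(C)=O)ccc3OC)c(-c3ccc(OCc4ccccc4)cc3)oc2c1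
F8 | step 8 | 2-{3-[2-(4-hydroxyphenyl)-5,7-dimethoxy-4-oxo-4H-chromen-3-yl]-4-methoxyphenyl}-5,7-dihydroxy-4H-chromen-4-one | COc1cc(OC)c2c(=O)c(-c3cc(-c4cc(=O)c5c(O)cc(O)cc5o4)ccc3OC)c(-c3ccc(O)cc3)oc2c1
A1 | alternative 1 | 3-(3-{2-[4-(benzyloxy)phenyl]-5,7-dimethoxy-4-oxo-4H-chromen-3-yl}-4-methoxyphenyl)prop-2-ynoic acid | COc1cc(OC)c2c(=O)c(-c3cc(C#CC(=O)O)ccc3OC)c(-c3ccc(OCc4ccccc4)cc3)oc2c1
A2 | alternative 1 | 3,5-bis(benzyloxy)-2-(trimethylsilyl)phenyl trifluoromethanesulfonate | C[Si](C)(C)c1c(OCc2ccccc2)cc(OCc2ccccc2)cc1OS(=O)(=O)C(F)(F)F
A3 | alternative 1 | 3,5-bis(benzyloxy)benzyne | C1#CC(OCc2ccccc2)=CC(OCc2ccccc2)=C1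
A4 | alternative 1 | 1-[2,4-bis(benzyloxy)-6-hydroxyphenyl]-3-(3-{2-[4-(benzyloxy)phenyl]-5,7-dimethoxy-4-oxo-4H-chromen-3-yl}-4-methoxyphenyl)prop-2-yn-1-one | COc1cc(OC)c2c(=O)c(-c3cc(C#CC(=O)c4c(O)cc(OCc5ccccc5)cc4OCc4ccccc4)ccc3OC)c(-c3ccc(OCc4ccccc4)cc3)oc2c1
A5 | alternative 2 | methyl 4-[6-(3-{2-[4-(benzyloxy)phenyl]-5,7-dimethoxy-4-oxo-4H-chromen-3-yl}-4-methoxyphenyl)-4-oxo-4H-pyran-2-yl]-3-oxobutanoate | COc1cc(OC)c2c(=O)c(-c3cc(-c4cc(=O)cc(CC(=O)CC(=O)OC)o4)ccc3OC)c(-c3ccc(OCc4ccccc4)cc3)oc2c1
A6 | alternative 2 | 2-(3-{2-[4-(benzyloxy)phenyl]-5,7-dimethoxy-4-oxo-4H-chromen-3-yl}-4-methoxyphenyl)-5,7-dihydroxy-4H-chromen-4-one | COc1cc(OC)c2c(=O)c(-c3cc(-c4cc(=O)c5c(O)cc(O)cc5o4)ccc3OC)c(-c3ccc(OCc4ccccc4)cc3)oc2c1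
A7 | alternative 3 | 5,7-bis(benzyloxy)-2-{3-[2-(2-hydroxy-4,6-dimethoxyphenyl)-2-oxoethyl]-4-methoxyphenyl}-4H-chromen-4-one | COc1cc(O)c(C(=O)Cc2cc(-c3cc(=O)c4c(OCc5ccccc5)cc(OCc5ccccc5)cc4o3)ccc2OC)c(OC)c1
A8 | alternative 3 | 5,7-bis(benzyloxy)-2-(3-{2-[4-(benzyloxy)phenyl]-5,7-dimethoxy-4-oxo-4H-chromen-3-yl}-4-methoxyphenyl)-4H-chromen-4-one (identical with 15) | COc1cc(OC)c2c(=O)c(-c3cc(-c4cc(=O)c5c(OCc6ccccc6)cc(OCc6ccccc6)cc5o4)ccc3OC)c(-c3ccc(OCc4ccccc4)cc3)oc2c1
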